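**Retrosynthetic overview**
1. Target 31 ⇐ Evans–Tishchenko reduction (acetaldehyde) of macrocyclic β-hydroxy enone 30, which sets C1 and places the acetate on O3.
2. Ten-membered ring (formed last) ⇐ intramolecular Ni/Cr coupling C1–C10 of aldehyde/(Z)-vinyl iodide 27, then oxidation to the enone.
3. 27 ⇐ lactone 12 by Ni/Cr coupling with aldehyde 13 (C3–C4), CBS reduction (C3), (Z)-iodo-olefination at C9, lactone α-methylenation and angeloylation of O8.
4. γ-Lactone 12 (formed first; C6/C7/C8 triad) ⇐ Fráter–Seebach allylation (C7), ynone transfer hydrogenation (C6), Red-Al/I2, alkene cleavage and lactol oxidation.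
5. First stereocentre C8 ⇐ ketoreductase reduction of achiral keto ester 3 (from 1 + 2).

Assumption: C1–C15 in the text follow germacranolide numbering of the target (O6 in the lactone, angelate on O8, acetate on O3, hydroxyl on C1), and the (S)-selective ketoreductase for 3 is picked from a commercial screening panel.

**Step 1**
Reactants: 1 ethyl 4-chloro-3-oxobutanoate; 2 4-methoxybenzyl alcohol
Product: 3 ethyl 4-[(4-methoxybenzyl)oxy]-3-oxobutanoate
Conditions: NaH (2.2 equiv), THF, 0 °C → rt; AcOH quench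
Reagents that add atoms: none
Why: Williamson etherification in which the alkoxide of 2 displaces the primary chloride of the sodium enolate of 1, with no stereocentre involved.

**Step 2**
Reactants: 3 ethyl 4-[(4-methoxybenzyl)oxy]-3-oxobutanoate
Product: 4 ethyl (3S)-3-hydroxy-4-[(4-methoxybenzyl)oxy]butanoate
Conditions: ketoreductase (KRED, (S)-selective), NADP+ (cat.), iPrOH, phosphate buffer pH 7, 30 °C
Reagents that add atoms: none
Why: Enzymatic asymmetric reduction of a β-keto ester by a ketoreductase (NADPH hydride, recycled by isopropanol) attacks one carbonyl face only and sets the first stereocentre, C8, in high ee.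

**Step 3**
Reactants: 4 ethyl (3S)-3-hydroxy-4-[(4-methoxybenzyl)oxy]butanoate
Product: 5 ethyl (2R,3S)-2-allyl-3-hydroxy-4-[(4-methoxybenzyl)oxy]butanoate
Conditions: LiN(iPr)2 (2.2 equiv), THF, −78 → −20 °C; allyl bromide, DMPU, −78 → −10 °C
Reagents that add atoms: allyl bromide, C=CCBr
Why: Fráter–Seebach alkylation of the chelated lithium alkoxide–enolate dianion is anti-selective (typically >95:5), which sets C7 anti to O8 as the target requires.

**Step 4**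
Reactants: 5 ethyl (2R,3S)-2-allyl-3-hydroxy-4-[(4-methoxybenzyl)oxy]butanoate
Product: 6 ethyl (2R,3S)-2-allyl-4-[(4-methoxybenzyl)oxy]-3-(triethylsilyloxy)butanoate
Conditions: Et3SiCl, imidazole, DMF, 0 °C → rt
Reagents that add atoms: chlorotriethylsilane, CC[Si](Cl)(CC)CC
Why: Silylation masks O8 (the later angelate site) with the most acid-labile silyl group of the route, without touching a stereocentre.

**Step 5**
Reactants: 6 ethyl (2R,3S)-2-allyl-4-[(4-methoxybenzyl)oxy]-3-(triethylsilyloxy)butanoate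
Product: 7 (2R,3S)-2-allyl-N-methoxy-4-[(4-methoxybenzyl)oxy]-N-methyl-3-(triethylsilyloxy)butanamide
Conditions: MeNH(OMe)·HCl, iPrMgCl, THF, −20 → 0 °C
Reagents that add atoms: N,O-dimethylhydroxylamine hydrochloride, CNOC.Cl
Why: Weinreb amide formation by aminolysis of the ester with the chloromagnesium amide gives a mono-addition acyl donor and leaves C7 and C8 untouched.

**Step 6**
Reactants: 7 (2R,3S)-2-allyl-N-methoxy-4-[(4-methoxybenzyl)oxy]-N-methyl-3-(triethylsilyloxy)butanamide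
Product: 8 (5R,6S)-5-allyl-7-[(4-methoxybenzyl)oxy]-6-(triethylsilyloxy)hept-2-yn-4-one
Conditions: CH3C≡CMgBr, THF, −20 → 0 °C
Reagents that add atoms: 1-propynylmagnesium bromide, CC#C[Mg]Br
Why: Grignard addition to a Weinreb amide stops at the chelated tetrahedral intermediate and releases the ynone on work-up, with the α-stereocentre C7 preserved at low temperature.

**Step 7**
Reactants: 8 (5R,6S)-5-allyl-7-[(4-methoxybenzyl)oxy]-6-(triethylsilyloxy)hept-2-yn-4-one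
Product: 9 (4R,5S,6S)-5-allyl-7-[(4-methoxybenzyl)oxy]-6-(triethylsilyloxy)hept-2-yn-4-ol
Conditions: Ru[(R,R)-TsDPEN](p-cymene) (2 mol %), iPrOH, rt
Reagents that add atoms: none
Why: Noyori asymmetric transfer hydrogenation of an ynone under base-free conditions is catalyst-controlled, and the (R,R) ligand gives the (R)-propargylic alcohol, placing O6 syn to O8 and anti to the allyl group.

**Step 8**
Reactants: 9 (4R,5S,6S)-5-allyl-7-[(4-methoxybenzyl)oxy]-6-(triethylsilyloxy)hept-2-yn-4-ol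
Product: 10 (2Z,4R,5S,6S)-5-allyl-2-iodo-7-[(4-methoxybenzyl)oxy]-6-(triethylsilyloxy)hept-2-en-4-ol
Conditions: NaAlH2(OCH2CH2OMe)2 (Red-Al), THF, 0 °C → rt; EtOAc; I2, −78 → 0 °C
Reagents that add atoms: iodine, [I][I]
Why: Hydroxyl-directed trans-hydroalumination of the propargylic alcohol puts aluminium on the distal carbon, and iodinolysis with retention gives the (Z)-vinyl iodide (iodine cis to C6), which fixes the geometry of the future C4=C5 bond.

**Step 9**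
Reactants: 10 (2Z,4R,5S,6S)-5-allyl-2-iodo-7-[(4-methoxybenzyl)oxy]-6-(triethylsilyloxy)hept-2-en-4-ol
Product: 12 (4S,5R)-5-[(Z)-2-iodoprop-1-enyl]-4-[(1S)-2-[(4-methoxybenzyl)oxy]-1-(triethylsilyloxy)ethyl]oxolan-2-one, via lactol 11 (not isolated)
Conditions: OsO4 (2 mol %), NaIO4, 2,6-lutidine, dioxane/H2O, rt; then TEMPO (cat.), PhI(OAc)2, CH2Cl2, rt
Reagents that add atoms: sodium periodate, [Na+].[O-]I(=O)(=O)=O
Why: Lemieux–Johnson cleavage of the only monosubstituted alkene (the iodoalkene is electron-poor and hindered) gives an aldehyde that closes on the free O6 hydroxyl, and TEMPO oxidation of the lactol gives the γ-lactone whose cis C6/C7 relationship follows from the centres already set.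

**Step 10**
Reactants: 12 (4S,5R)-5-[(Z)-2-iodoprop-1-enyl]-4-[(1S)-2-[(4-methoxybenzyl)oxy]-1-(triethylsilyloxy)ethyl]oxolan-2-one; 13 3-(tert-butyldimethylsilyloxy)propanal
Product: 14 lactone allylic alcohol (C3 epimers) carrying the (1Z)-5-(tert-butyldimethylsilyloxy)-3-hydroxy-2-methylpent-1-enyl chain on C6
Conditions: CrCl2 (6 equiv), NiCl2 (2 mol %), DMSO, rt
Reagents that add atoms: none
Why: Nozaki–Hiyama–Kishi coupling (nickel-catalysed, mediated by divalent chromium) joins C4 to C3 with retention of the Z geometry and tolerates the lactone, while the unselective C3 carbinol is corrected in the next two steps.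

**Step 11**
Reactants: 14 lactone allylic alcohol (C3 epimers)
Product: 15 (4S,5S)-5-[(1Z)-5-(tert-butyldimethylsilyloxy)-2-methyl-3-oxopent-1-enyl]-4-[(1S)-2-[(4-methoxybenzyl)oxy]-1-(triethylsilyloxy)ethyl]oxolan-2-one
Conditions: Dess–Martin periodinane, NaHCO3, CH2Cl2, 0 °C → rt
Reagents that add atoms: none
Why: Dess–Martin oxidation converges both C3 epimers to one Z-enone, which cannot cyclise to a furan because its γ-oxygen is tied up in the lactone.

**Step 12**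
Reactants: 15 Z-enone lactone
Product: 16 (4S,5S)-5-[(1Z,3S)-5-(tert-butyldimethylsilyloxy)-3-hydroxy-2-methylpent-1-enyl]-4-[(1S)-2-[(4-methoxybenzyl)oxy]-1-(triethylsilyloxy)ethyl]oxolan-2-one
Conditions: (R)-2-methyl-CBS-oxazaborolidine (0.5 equiv), catecholborane, toluene, −78 °C
Reagents that add atoms: none
Why: Corey–Bakshi–Shibata reduction with the (R)-oxazaborolidine treats the α-methyl alkenyl group as the large substituent and gives the (S)-allylic alcohol at C3 by reagent control, without reducing the lactone.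

**Step 13**
Reactants: 16 (3S)-allylic alcohol lactone
Product: 17 (4S,5S)-5-[(1Z,3S)-3,5-bis(tert-butyldimethylsilyloxy)-2-methylpent-1-enyl]-4-[(1S)-2-[(4-methoxybenzyl)oxy]-1-(triethylsilyloxy)ethyl]oxolan-2-one
Conditions: t-BuMe2SiOTf, 2,6-lutidine, CH2Cl2, −78 °C
Reagents that add atoms: tert-butyldimethylsilyl trifluoromethanesulfonate, CC(C)(C)[Si](C)(C)OS(=O)(=O)C(F)(F)F
Why: Silylation of the hindered C3 alcohol gives the most robust silyl ether of the route, which is kept until the last deprotection.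

**Step 14**
Reactants: 17 tris-silyl 4-methoxybenzyl ether lactone
Product: 18 (4S,5S)-5-[(1Z,3S)-3,5-bis(tert-butyldimethylsilyloxy)-2-methylpent-1-enyl]-4-[(1S)-2-hydroxy-1-(triethylsilyloxy)ethyl]oxolan-2-one
Conditions: DDQ, CH2Cl2/pH 7 buffer, 0 °C
Reagents that add atoms: none
Why: Oxidative cleavage of the 4-methoxybenzyl ether by DDQ (benzylic hydride abstraction, then hydrolysis) frees the C9 alcohol and leaves silyl ethers, lactone and alkene intact.

**Step 15**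
Reactants: 18 primary alcohol lactone
Product: 19 (4S,5S)-5-[(1Z,3S)-3,5-bis(tert-butyldimethylsilyloxy)-2-methylpent-1-enyl]-4-[(1S)-2-oxo-1-(triethylsilyloxy)ethyl]oxolan-2-one
Conditions: Dess–Martin periodinane, NaHCO3, CH2Cl2, 0 °C → rt
Reagents that add atoms: none
Why: Dess–Martin oxidation gives the α-silyloxy aldehyde under buffered, non-epimerising conditions.

**Step 16**
Reactants: 19 α-silyloxy aldehyde lactone
Product: 20 (4S,5S)-5-[(1Z,3S)-3,5-bis(tert-butyldimethylsilyloxy)-2-methylpent-1-enyl]-4-[(1S,2Z)-3-iodo-1-(triethylsilyloxy)but-2-enyl]oxolan-2-one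
Conditions: EtPPh3I, n-BuLi, THF, rt; I2, −78 °C; NaN(SiMe3)2, −20 °C; then 19, −78 °C
Reagents that add atoms: ethyltriphenylphosphonium iodide, CC[P+](c1ccccc1)(c1ccccc1)c1ccccc1.[I-]; iodine, [I][I]
Why: Stork–Zhao-type Wittig olefination with the α-iodo ylide Ph3P=C(I)CH3 is kinetically Z-selective at low temperature and installs C10, its methyl and the iodine cis to C8.

**Step 17**
Reactants: 20 (Z)-vinyl iodide lactone
Product: 23 (4S,5S)-5-[(1Z,3S)-3,5-bis(tert-butyldimethylsilyloxy)-2-methylpent-1-enyl]-4-[(1S,2Z)-3-iodo-1-(triethylsilyloxy)but-2-enyl]-3-methylideneoxolan-2-one, via Mannich base 21 (not isolated), via methiodide 22 (not isolated)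
Conditions: LiN(iPr)2, THF, −78 °C; CH2=NMe2 I (Eschenmoser salt), −78 → 0 °C; MeI, MeOH, rt; NaHCO3 (aq), CH2Cl2, rt
Reagents that add atoms: N,N-dimethylmethyleneiminium iodide, C=[N+](C)C.[I-]
Why: Lactone α-methylenation by Mannich reaction of the lithium enolate with Eschenmoser's salt, N-methylation and Hofmann-type elimination makes C11 sp2 without affecting a stereocentre, and it is done before any acyl ester is present.

**Step 18**
Reactants: 23 α-methylene lactone triethylsilyl ether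
Product: 24 (4R,5S)-5-[(1Z,3S)-3,5-bis(tert-butyldimethylsilyloxy)-2-methylpent-1-enyl]-4-[(1S,2Z)-1-hydroxy-3-iodobut-2-enyl]-3-methylideneoxolan-2-one
Conditions: PPTS (cat.), MeOH/CH2Cl2, 0 °C
Reagents that add atoms: none
Why: Acid-catalysed methanolysis removes only the triethylsilyl ether because it is far more acid-labile than the primary and secondary tert-butyldimethylsilyl ethers.

**Step 19**
Reactants: 24 C8 alcohol
Product: 25 (1S,2Z)-1-[(2S,3S)-2-[(1Z,3S)-3,5-bis(tert-butyldimethylsilyloxy)-2-methylpent-1-enyl]-4-methylidene-5-oxooxolan-3-yl]-3-iodobut-2-enyl (2Z)-2-methylbut-2-enoate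
Conditions: angelic acid, 2,4,6-trichlorobenzoyl chloride, Et3N, toluene, rt; then 24, 75 °C
Reagents that add atoms: angelic acid, C/C=C(/C)C(=O)O
Why: Yamaguchi-type esterification through the mixed 2,4,6-trichlorobenzoic anhydride acylates the hindered allylic alcohol with retention at C8, and leaving out DMAP avoids angelate-to-tiglate isomerisation.

**Step 20**
Reactants: 25 angelate bis-silyl ether
Product: 26 (1S,2Z)-1-[(2S,3S)-2-[(1Z,3S)-3-(tert-butyldimethylsilyloxy)-5-hydroxy-2-methylpent-1-enyl]-4-methylidene-5-oxooxolan-3-yl]-3-iodobut-2-enyl (2Z)-2-methylbut-2-enoate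
Conditions: HF·pyridine, pyridine, THF, 0 °C
Reagents that add atoms: none
Why: Buffered HF·pyridine cleaves the unhindered primary silyl ether much faster than the hindered secondary allylic one.

**Step 21**
Reactants: 26 primary alcohol
Product: 27 (1S,2Z)-1-[(2S,3S)-2-[(1Z,3S)-3-(tert-butyldimethylsilyloxy)-2-methyl-5-oxopent-1-enyl]-4-methylidene-5-oxooxolan-3-yl]-3-iodobut-2-enyl (2Z)-2-methylbut-2-enoate
Conditions: Dess–Martin periodinane, NaHCO3, CH2Cl2, 0 °C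
Reagents that add atoms: none
Why: Dess–Martin oxidation gives the β-silyloxy aldehyde under buffered conditions that avoid β-elimination.

**Step 22**
Reactants: 27 aldehyde (Z)-vinyl iodide
Product: 28 (3aS,4R,5Z,9S,10Z,11aS)-9-(tert-butyldimethylsilyloxy)-7-hydroxy-6,10-dimethyl-3-methylidene-2-oxo-2,3,3a,4,7,8,9,11a-octahydrocyclodeca[b]furan-4-yl (2Z)-2-methylbut-2-enoate (C1 epimers)
Conditions: CrCl2 (15 equiv), NiCl2 (0.2 equiv), DMSO, 2 mM, rt
Reagents that add atoms: none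
Why: Intramolecular Nozaki–Hiyama–Kishi reaction at high dilution forms the C1–C10 bond and the ten-membered ring with retention of the Z geometry, helped by the two Z-alkenes and the cis-lactone, and the C1 epimer ratio does not matter.

**Step 23**
Reactants: 28 macrocyclic allylic alcohol (C1 epimers)
Product: 29 (3aS,4R,5Z,9S,10Z,11aS)-9-(tert-butyldimethylsilyloxy)-6,10-dimethyl-3-methylidene-2,7-dioxo-2,3,3a,4,7,8,9,11a-octahydrocyclodeca[b]furan-4-yl (2Z)-2-methylbut-2-enoate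
Conditions: Dess–Martin periodinane, NaHCO3, CH2Cl2, 0 °C → rt
Reagents that add atoms: none
Why: Dess–Martin oxidation converges the C1 epimers to the Z-enone, whose γ-oxygen O8 is already acylated and so cannot form a transannular hemiketal.

**Step 24**
Reactants: 29 macrocyclic enone silyl ether
Product: 30 (3aS,4R,5Z,9S,10Z,11aS)-9-hydroxy-6,10-dimethyl-3-methylidene-2,7-dioxo-2,3,3a,4,7,8,9,11a-octahydrocyclodeca[b]furan-4-yl (2Z)-2-methylbut-2-enoate
Conditions: HF·pyridine, THF, 0 °C → rt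
Reagents that add atoms: none
Why: Fluoride-mediated desilylation under mildly acidic, non-basic conditions frees the C3 hydroxyl without β-elimination, retro-aldol cleavage or angelate isomerisation.

**Step 25**
Reactants: 30 macrocyclic β-hydroxy enone
Product: 31 (3aS,4R,5Z,7S,9S,10Z,11aS)-9-acetoxy-7-hydroxy-6,10-dimethyl-3-methylidene-2-oxo-2,3,3a,4,7,8,9,11a-octahydrocyclodeca[b]furan-4-yl (2Z)-2-methylbut-2-enoate
Conditions: SmI2 (0.3 equiv), CH3CHO (10 equiv), THF, −10 °C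
Reagents that add atoms: acetaldehyde, CC=O
Why: Evans–Tishchenko reduction, in which the hemiacetal of the C3 hydroxyl and acetaldehyde bound to trivalent samarium delivers hydride intramolecularly to the C1 ketone through a chair transition state, gives the 1,3-anti diol monoester with the acetate on O3 and the free (S)-hydroxyl at C1.

**Compound list**
1 | ethyl 4-chloro-3-oxobutanoate | CCOC(=O)CC(=O)CCl | starting material
2 | 4-methoxybenzyl alcohol | COc1ccc(CO)cc1 | starting material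
3 | ethyl 4-[(4-methoxybenzyl)oxy]-3-oxobutanoate | CCOC(=O)CC(=O)COCc1ccc(OC)cc1 | intermediate
4 | ethyl (3S)-3-hydroxy-4-[(4-methoxybenzyl)oxy]butanoate | CCOC(=O)C[C@H](O)COCc1ccc(OC)cc1 | intermediate
5 | ethyl (2R,3S)-2-allyl-3-hydroxy-4-[(4-methoxybenzyl)oxy]butanoate | CCOC(=O)[C@H](CC=C)[C@H](O)COCc1ccc(OC)cc1 | intermediate
6 | ethyl (2R,3S)-2-allyl-4-[(4-methoxybenzyl)oxy]-3-(triethylsilyloxy)butanoate | CCOC(=O)[C@H](CC=C)[C@H](O[Si](CC)(CC)CC)COCc1ccc(OC)cc1 | intermediate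
7 | (2R,3S)-2-allyl-N-methoxy-4-[(4-methoxybenzyl)oxy]-N-methyl-3-(triethylsilyloxy)butanamide | CON(C)C(=O)[C@H](CC=C)[C@H](O[Si](CC)(CC)CC)COCc1ccc(OC)cc1 | intermediate
8 | (5R,6S)-5-allyl-7-[(4-methoxybenzyl)oxy]-6-(triethylsilyloxy)hept-2-yn-4-one | CC#CC(=O)[C@H](CC=C)[C@H](O[Si](CC)(CC)CC)COCc1ccc(OC)cc1 | intermediate
9 | (4R,5S,6S)-5-allyl-7-[(4-methoxybenzyl)oxy]-6-(triethylsilyloxy)hept-2-yn-4-ol | CC#C[C@H](O)[C@H](CC=C)[C@H](O[Si](CC)(CC)CC)COCc1ccc(OC)cc1 | intermediate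
10 | (2Z,4R,5S,6S)-5-allyl-2-iodo-7-[(4-methoxybenzyl)oxy]-6-(triethylsilyloxy)hept-2-en-4-ol | C/C(I)=C/[C@H](O)[C@H](CC=C)[C@H](O[Si](CC)(CC)CC)COCc1ccc(OC)cc1 | intermediate
11 | (4S,5R)-5-[(Z)-2-iodoprop-1-enyl]-4-[(1S)-2-[(4-methoxybenzyl)oxy]-1-(triethylsilyloxy)ethyl]oxolan-2-ol (anomer mixture) | OC1C[C@H]([C@H](O[Si](CC)(CC)CC)COCc2ccc(OC)cc2)[C@H](/C=C(/C)I)O1 | intermediate (not isolated)
12 | (4S,5R)-5-[(Z)-2-iodoprop-1-enyl]-4-[(1S)-2-[(4-methoxybenzyl)oxy]-1-(triethylsilyloxy)ethyl]oxolan-2-one | O=C1C[C@H]([C@H](O[Si](CC)(CC)CC)COCc2ccc(OC)cc2)[C@H](/C=C(/C)I)O1 | intermediate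
13 | 3-(tert-butyldimethylsilyloxy)propanal | O=CCCO[Si](C)(C)C(C)(C)C | starting material
14 | (4S,5S)-5-[(1Z)-5-(tert-butyldimethylsilyloxy)-3-hydroxy-2-methylpent-1-enyl]-4-[(1S)-2-[(4-methoxybenzyl)oxy]-1-(triethylsilyloxy)ethyl]oxolan-2-one (C3 epimers) | O=C1C[C@H]([C@H](O[Si](CC)(CC)CC)COCc2ccc(OC)cc2)[C@H](/C=C(/C)C(O)CCO[Si](C)(C)C(C)(C)C)O1 | intermediate
15 | (4S,5S)-5-[(1Z)-5-(tert-butyldimethylsilyloxy)-2-methyl-3-oxopent-1-enyl]-4-[(1S)-2-[(4-methoxybenzyl)oxy]-1-(triethylsilyloxy)ethyl]oxolan-2-one | O=C1C[C@H]([C@H](O[Si](CC)(CC)CC)COCc2ccc(OC)cc2)[C@H](/C=C(/C)C(=O)CCO[Si](C)(C)C(C)(C)C)O1 | intermediate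
16 | (4S,5S)-5-[(1Z,3S)-5-(tert-butyldimethylsilyloxy)-3-hydroxy-2-methylpent-1-enyl]-4-[(1S)-2-[(4-methoxybenzyl)oxy]-1-(triethylsilyloxy)ethyl]oxolan-2-one | O=C1C[C@H]([C@H](O[Si](CC)(CC)CC)COCc2ccc(OC)cc2)[C@H](/C=C(/C)[C@@H](O)CCO[Si](C)(C)C(C)(C)C)O1 | intermediate
17 | (4S,5S)-5-[(1Z,3S)-3,5-bis(tert-butyldimethylsilyloxy)-2-methylpent-1-enyl]-4-[(1S)-2-[(4-methoxybenzyl)oxy]-1-(triethylsilyloxy)ethyl]oxolan-2-one | O=C1C[C@H]([C@H](O[Si](CC)(CC)CC)COCc2ccc(OC)cc2)[C@H](/C=C(/C)[C@@H](O[Si](C)(C)C(C)(C)C)CCO[Si](C)(C)C(C)(C)C)O1 | intermediate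
18 | (4S,5S)-5-[(1Z,3S)-3,5-bis(tert-butyldimethylsilyloxy)-2-methylpent-1-enyl]-4-[(1S)-2-hydroxy-1-(triethylsilyloxy)ethyl]oxolan-2-one | O=C1C[C@H]([C@H](O[Si](CC)(CC)CC)CO)[C@H](/C=C(/C)[C@@H](O[Si](C)(C)C(C)(C)C)CCO[Si](C)(C)C(C)(C)C)O1 | intermediate
19 | (4S,5S)-5-[(1Z,3S)-3,5-bis(tert-butyldimethylsilyloxy)-2-methylpent-1-enyl]-4-[(1S)-2-oxo-1-(triethylsilyloxy)ethyl]oxolan-2-one | O=C1C[C@H]([C@H](O[Si](CC)(CC)CC)C=O)[C@H](/C=C(/C)[C@@H](O[Si](C)(C)C(C)(C)C)CCO[Si](C)(C)C(C)(C)C)O1 | intermediate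
20 | (4S,5S)-5-[(1Z,3S)-3,5-bis(tert-butyldimethylsilyloxy)-2-methylpent-1-enyl]-4-[(1S,2Z)-3-iodo-1-(triethylsilyloxy)but-2-enyl]oxolan-2-one | O=C1C[C@H]([C@H](O[Si](CC)(CC)CC)/C=C(/C)I)[C@H](/C=C(/C)[C@@H](O[Si](C)(C)C(C)(C)C)CCO[Si](C)(C)C(C)(C)C)O1 | intermediate
21 | 3-[(dimethylamino)methyl] derivative of 20 (C11 epimers) | O=C1C(CN(C)C)[C@H]([C@H](O[Si](CC)(CC)CC)/C=C(/C)I)[C@H](/C=C(/C)[C@@H](O[Si](C)(C)C(C)(C)C)CCO[Si](C)(C)C(C)(C)C)O1 | intermediate (not isolated)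
22 | trimethylammonium iodide (methiodide) of 21 | O=C1C(C[N+](C)(C)C)[C@H]([C@H](O[Si](CC)(CC)CC)/C=C(/C)I)[C@H](/C=C(/C)[C@@H](O[Si](C)(C)C(C)(C)C)CCO[Si](C)(C)C(C)(C)C)O1.[I-] | intermediate (not isolated)
23 | (4S,5S)-5-[(1Z,3S)-3,5-bis(tert-butyldimethylsilyloxy)-2-methylpent-1-enyl]-4-[(1S,2Z)-3-iodo-1-(triethylsilyloxy)but-2-enyl]-3-methylideneoxolan-2-one | C=C1C(=O)O[C@@H](/C=C(/C)[C@@H](O[Si](C)(C)C(C)(C)C)CCO[Si](C)(C)C(C)(C)C)[C@H]1[C@H](O[Si](CC)(CC)CC)/C=C(/C)I | intermediate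
24 | (4R,5S)-5-[(1Z,3S)-3,5-bis(tert-butyldimethylsilyloxy)-2-methylpent-1-enyl]-4-[(1S,2Z)-1-hydroxy-3-iodobut-2-enyl]-3-methylideneoxolan-2-one | C=C1C(=O)O[C@@H](/C=C(/C)[C@@H](O[Si](C)(C)C(C)(C)C)CCO[Si](C)(C)C(C)(C)C)[C@H]1[C@H](O)/C=C(/C)I | intermediate
25 | (1S,2Z)-1-[(2S,3S)-2-[(1Z,3S)-3,5-bis(tert-butyldimethylsilyloxy)-2-methylpent-1-enyl]-4-methylidene-5-oxooxolan-3-yl]-3-iodobut-2-enyl (2Z)-2-methylbut-2-enoate | C=C1C(=O)O[C@@H](/C=C(/C)[C@@H](O[Si](C)(C)C(C)(C)C)CCO[Si](C)(C)C(C)(C)C)[C@H]1[C@H](OC(=O)/C(C)=C\C)/C=C(/C)I | intermediate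
26 | (1S,2Z)-1-[(2S,3S)-2-[(1Z,3S)-3-(tert-butyldimethylsilyloxy)-5-hydroxy-2-methylpent-1-enyl]-4-methylidene-5-oxooxolan-3-yl]-3-iodobut-2-enyl (2Z)-2-methylbut-2-enoate | C=C1C(=O)O[C@@H](/C=C(/C)[C@@H](O[Si](C)(C)C(C)(C)C)CCO)[C@H]1[C@H](OC(=O)/C(C)=C\C)/C=C(/C)I | intermediate
27 | (1S,2Z)-1-[(2S,3S)-2-[(1Z,3S)-3-(tert-butyldimethylsilyloxy)-2-methyl-5-oxopent-1-enyl]-4-methylidene-5-oxooxolan-3-yl]-3-iodobut-2-enyl (2Z)-2-methylbut-2-enoate | C=C1C(=O)O[C@@H](/C=C(/C)[C@@H](O[Si](C)(C)C(C)(C)C)CC=O)[C@H]1[C@H](OC(=O)/C(C)=C\C)/C=C(/C)I | intermediate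
28 | (3aS,4R,5Z,9S,10Z,11aS)-9-(tert-butyldimethylsilyloxy)-7-hydroxy-6,10-dimethyl-3-methylidene-2-oxo-2,3,3a,4,7,8,9,11a-octahydrocyclodeca[b]furan-4-yl (2Z)-2-methylbut-2-enoate (C1 epimers) | C=C1C(=O)O[C@H]2/C=C(/C)[C@@H](O[Si](C)(C)C(C)(C)C)CC(O)/C(C)=C\[C@@H](OC(=O)/C(C)=C\C)[C@@H]12 | intermediate
29 | (3aS,4R,5Z,9S,10Z,11aS)-9-(tert-butyldimethylsilyloxy)-6,10-dimethyl-3-methylidene-2,7-dioxo-2,3,3a,4,7,8,9,11a-octahydrocyclodeca[b]furan-4-yl (2Z)-2-methylbut-2-enoate | C=C1C(=O)O[C@H]2/C=C(/C)[C@@H](O[Si](C)(C)C(C)(C)C)CC(=O)/C(C)=C\[C@@H](OC(=O)/C(C)=C\C)[C@@H]12 | intermediate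
30 | (3aS,4R,5Z,9S,10Z,11aS)-9-hydroxy-6,10-dimethyl-3-methylidene-2,7-dioxo-2,3,3a,4,7,8,9,11a-octahydrocyclodeca[b]furan-4-yl (2Z)-2-methylbut-2-enoate | C=C1C(=O)O[C@H]2/C=C(/C)[C@@H](O)CC(=O)/C(C)=C\[C@@H](OC(=O)/C(C)=C\C)[C@@H]12 | intermediate
31 | (3aS,4R,5Z,7S,9S,10Z,11aS)-9-acetoxy-7-hydroxy-6,10-dimethyl-3-methylidene-2-oxo-2,3,3a,4,7,8,9,11a-octahydrocyclodeca[b]furan-4-yl (2Z)-2-methylbut-2-enoate | C=C1C(=O)O[C@H]2/C=C(/C)[C@@H](OC(C)=O)C[C@H](O)/C(C)=C\[C@@H](OC(=O)/C(C)=C\C)[C@@H]12 | target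

**Step count and risks**
Total: 25 steps. Longest linear sequence: 25 steps (1 → 31); aldehyde 13 is used as bought.

Steps most likely to fail:

- Step 22 (ten-membered ring closure by Ni/Cr coupling; strain and oligomerisation are the risks). The fallback sets out from 27 and comes back at 29, skipping 28. Pinnick oxidation (NaClO2, NaH2PO4, 2-methyl-2-butene) gives the iodo acid F3. Stannylation with zerovalent palladium (Pd(PPh3)4, Me3SnSnMe3, iPr2NEt) gives the stannyl acid F4. 1-Chloro-N,N,2-trimethylpropenylamine gives the acid chloride F5. Intramolecular Stille acylation (Pd2(dba)3, tri(2-furyl)phosphine, high dilution) then closes the ring directly to enone 29.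

- Step 16 (Z-iodo-olefination of a hindered α-silyloxy aldehyde; modest yield and Z/E ratio are the risks). The fallback sets out from 19 and comes back at 20. Ramirez olefination (CBr4, PPh3, 2,6-lutidine, CH2Cl2, 0 °C) gives the dibromoalkene F1. Negishi coupling (MeZnCl, PdCl2(DPEphos), THF) replaces only the bromide trans to the chain and gives the (Z)-bromoalkene F2. Copper-catalysed halogen exchange (CuI, N,N′-dimethylethylenediamine, NaI, dioxane, 110 °C) proceeds with retention and returns to 20.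

- Step 25 (Evans–Tishchenko reduction inside the macrocycle; the ring may disfavour the chair transition state and SmI2 may touch the Michael acceptors). The fallback sets out from 30 and comes back at 31. Acetylation (Ac2O, pyridine, 0 °C, no DMAP) gives the keto acetate F6. Reagent-controlled reduction of the C1 ketone with (R)-2-methyl-CBS-oxazaborolidine and catecholborane at −78 °C then gives 31.

**Further compounds**
F1 | step 16 | (4S,5S)-5-[(1Z,3S)-3,5-bis(tert-butyldimethylsilyloxy)-2-methylpent-1-enyl]-4-[(1S)-3,3-dibromo-1-(triethylsilyloxy)prop-2-enyl]oxolan-2-one | O=C1C[C@H]([C@H](O[Si](CC)(CC)CC)C=C(Br)Br)[C@H](/C=C(/C)[C@@H](O[Si](C)(C)C(C)(C)C)CCO[Si](C)(C)C(C)(C)C)O1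
F2 | step 16 | (4S,5S)-5-[(1Z,3S)-3,5-bis(tert-butyldimethylsilyloxy)-2-methylpent-1-enyl]-4-[(1S,2Z)-3-bromo-1-(triethylsilyloxy)but-2-enyl]oxolan-2-one | O=C1C[C@H]([C@H](O[Si](CC)(CC)CC)/C=C(/C)Br)[C@H](/C=C(/C)[C@@H](O[Si](C)(C)C(C)(C)C)CCO[Si](C)(C)C(C)(C)C)O1
F3 | step 22 | (3S,4Z)-3-(tert-butyldimethylsilyloxy)-5-[(2S,3S)-3-[(1S,2Z)-3-iodo-1-[(2Z)-2-methylbut-2-enoyloxy]but-2-enyl]-4-methylidene-5-oxooxolan-2-yl]-4-methylpent-4-enoic acid | C=C1C(=O)O[C@@H](/C=C(/C)[C@@H](O[Si](C)(C)C(C)(C)C)CC(=O)O)[C@H]1[C@H](OC(=O)/C(C)=C\C)/C=C(/C)I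
F4 | step 22 | (3S,4Z)-3-(tert-butyldimethylsilyloxy)-4-methyl-5-[(2S,3S)-4-methylidene-3-[(1S,2Z)-1-[(2Z)-2-methylbut-2-enoyloxy]-3-(trimethylstannyl)but-2-enyl]-5-oxooxolan-2-yl]pent-4-enoic acid | C=C1C(=O)O[C@@H](/C=C(/C)[C@@H](O[Si](C)(C)C(C)(C)C)CC(=O)O)[C@H]1[C@H](OC(=O)/C(C)=C\C)/C=C(/C)[Sn](C)(C)C
F5 | step 22 | acid chloride of F4 | C=C1C(=O)O[C@@H](/C=C(/C)[C@@H](O[Si](C)(C)C(C)(C)C)CC(=O)Cl)[C@H]1[C@H](OC(=O)/C(C)=C\C)/C=C(/C)[Sn](C)(C)C
F6 | step 25 | (3aS,4R,5Z,9S,10Z,11aS)-9-acetoxy-6,10-dimethyl-3-methylidene-2,7-dioxo-2,3,3a,4,7,8,9,11a-octahydrocyclodeca[b]furan-4-yl (2Z)-2-methylbut-2-enoate | C=C1C(=O)O[C@H]2/C=C(/C)[C@@H](OC(C)=O)CC(=O)/C(C)=C\[C@@H](OC(=O)/C(C)=C\C)[C@@H]12
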